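**Retrosynthetic overview**

1. Last disconnections: the 2'-O-sulfonyl group and the 5-O- and 7-O-benzyl groups of a fully protected flavone.
2. Key disconnection: the O1–C8a bond of ring C. O1 is the fourth oxygen on ring A and lies ortho to the methoxy-bearing C8, so ring A is bought as a 1,2,4-trioxygenated benzene and O1 is added last, by anodic closure of a 1,3-diketone enol oxygen onto C8a–H.
3. The diketone is cut at C2–C3 (crossed Claisen) into a ring A methyl ketone and a ring B methyl ester. The ring B phenol is masked as a tosylate (Ts = 4-methylbenzenesulfonyl): it deactivates ring B toward oxidation and, unlike a mesylate ortho to an ester, has no acidic α-hydrogen through which the Claisen base could close a benzoxathiinone dioxide.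
4. Ring A ketone: 2,4-dihydroxybenzaldehyde, dibenzylation, Dakin oxidation, O-methylation, para-bromination, lithiation and acetylation. Ring B ester: 2-hydroxy-4,5-dimethoxybenzoic acid, esterification, tosylation.
5. Ring order: rings A and B are bought; ring C is the only ring formed, in step 9.

Key step: step 9

Remark: the target has no stereocentre; diketone 15 is drawn as the diketo tautomer but should be present mainly as the chelated Z-enol, which is the species oxidized in step 9.

**Route**

Step 1
Reactants: 1 2,4-dihydroxybenzaldehyde; 2 benzyl bromide (two equivalents are consumed)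
Product: 3 2,4-bis(benzyloxy)benzaldehyde
Conditions: BnBr (2.4 equiv), K2CO3, DMF, 60 °C
Reagents that add atoms: benzyl bromide (second equivalent), BrCc1ccccc1
Why: Double Williamson ether synthesis; each of the two phenoxides is alkylated by one equivalent of the reactive benzylic bromide, the chelated 2-OH needing only mild heating in DMF.

Step 2
Reactants: 3 2,4-bis(benzyloxy)benzaldehyde
Product: 5 2,4-bis(benzyloxy)phenol, via aryl formate 4 (not isolated)
Conditions: mCPBA, CH2Cl2, 0 °C to rt; then K2CO3 (0.2 equiv), MeOH, rt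
Reagents that add atoms: 3-chloroperoxybenzoic acid, O=C(OO)c1cccc(Cl)c1
Why: Dakin-type Baeyer–Villiger oxidation; in the Criegee adduct the electron-rich dialkoxyaryl group migrates in preference to hydride, and the aryl formate is cleaved by mild methanolysis.

Step 3
Reactants: 5 2,4-bis(benzyloxy)phenol
Product: 6 2,4-bis(benzyloxy)-1-methoxybenzene
Conditions: MeI, K2CO3, acetone, reflux
Reagents that add atoms: iodomethane, CI
Why: Williamson O-methylation of the phenoxide, which fixes the future 8-OMe before the ring is functionalized further.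

Step 4
Reactants: 6 2,4-bis(benzyloxy)-1-methoxybenzene
Product: 7 1,5-bis(benzyloxy)-2-bromo-4-methoxybenzene
Conditions: NBS, MeCN, 0 °C, dark
Reagents that add atoms: N-bromosuccinimide, O=C1CCC(=O)N1Br
Why: Electrophilic aromatic bromination; the carbon para to one benzyloxy group and ortho to the other is the most activated unhindered site, as in the bromination of 1,2,4-trimethoxybenzene, so substitution should go there and not at the flanked carbon between the two benzyloxy groups or at the carbon activated by the methoxy group alone.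

Step 5
Reactants: 7 1,5-bis(benzyloxy)-2-bromo-4-methoxybenzene
Product: 10 1-[2,4-bis(benzyloxy)-5-methoxyphenyl]ethanone, via aryllithium 8 (not isolated), via lithium hemiaminal adduct 9 (not isolated)
Conditions: n-BuLi, THF, −78 °C; MeC(O)N(OMe)Me, −78 to 0 °C; 1 M HCl
Reagents that add atoms: N-methoxy-N-methylacetamide, CC(=O)N(C)OC
Why: Bromine–lithium exchange followed by Weinreb ketone synthesis; the chelated tetrahedral adduct stops the addition at the ketone stage, and Lewis-acid Friedel–Crafts conditions that would endanger the benzyl ethers are avoided.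

Step 6
Reactants: 11 2-hydroxy-4,5-dimethoxybenzoic acid
Product: 12 methyl 2-hydroxy-4,5-dimethoxybenzoate
Conditions: MeOH, H2SO4 (cat.), reflux
Reagents that add atoms: methanol, CO
Why: Fischer esterification of the carboxylic acid in excess methanol; the chelated phenol is untouched.

Step 7
Reactants: 12 methyl 2-hydroxy-4,5-dimethoxybenzoate
Product: 13 methyl 4,5-dimethoxy-2-(tosyloxy)benzoate
Conditions: TsCl, K2CO3, acetone, reflux
Reagents that add atoms: 4-methylbenzenesulfonyl chloride, Cc1ccc(S(=O)(=O)Cl)cc1
Why: Sulfonylation of the phenoxide; the tosylate withstands amide bases because it has no α-hydrogen, and it makes ring B electron-poorer for step 9.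

Step 8
Reactants: 10 1-[2,4-bis(benzyloxy)-5-methoxyphenyl]ethanone; 13 methyl 4,5-dimethoxy-2-(tosyloxy)benzoate
Product: 15 1-[2,4-bis(benzyloxy)-5-methoxyphenyl]-3-[4,5-dimethoxy-2-(tosyloxy)phenyl]propane-1,3-dione, via lithium enolate 14 (not isolated)
Conditions: LiN(SiMe3)2 (2.5 equiv), THF, −78 °C; 13, −78 °C to rt; 1 M HCl
Reagents that add atoms: none
Why: Crossed Claisen condensation; the ketone enolate acylates the non-enolizable ester and the second equivalent of base deprotonates the acidic diketone, which drives the equilibrium, while sulfonyl transfer to the neighbouring enolate oxygen would be an endocyclic substitution at sulfur and is geometrically disfavoured.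

Step 9
Reactants: 15 1-[2,4-bis(benzyloxy)-5-methoxyphenyl]-3-[4,5-dimethoxy-2-(tosyloxy)phenyl]propane-1,3-dione
Product: 18 5,7-bis(benzyloxy)-2-[4,5-dimethoxy-2-(tosyloxy)phenyl]-8-methoxychromen-4-one, via ring A radical cation 16 (not isolated), via arenium cation 17 (not isolated)
Conditions: undivided cell, graphite anode, Pt cathode, n-Bu4NPF6 (0.1 M), HFIP/CH2Cl2 (4:1), constant potential ca. +1.3 V vs Ag/AgCl (fixed by cyclic voltammetry at the first anodic wave), about 2.1 F/mol, rt
Reagents that add atoms: none
Why: Proposed new method: one-electron oxidation at the anode should take place in the trialkoxy ring A of the enol of 15, because ring B carries only two donor oxygens and an electron-withdrawing sulfonyloxy group, and gives radical cation 16; the enol oxygen on the ring B side then adds to C6 of ring A (the future C8a, ortho to the 5-OMe), loss of the enol proton and a second electron transfer give arenium cation 17, and loss of the C6 proton forms the aromatic pyranone while the cathode turns the two protons into H2. The closest known reaction type is the anodic dehydrogenative C–H/O–H cyclization, as in the lactonization of biaryl-2-carboxylic acids to benzocoumarins and the closure of anilides to benzoxazoles; closing a chromen-4-one with a 1,3-diketone enol oxygen has not been shown. Ring C is closed in a six-membered annulative mode, the oxygen attacking an ortho carbon of the arene radical cation (formally 6-endo with respect to the C4a–C8a bond), and no stereocentre is formed. Two selectivities are needed: ring A over ring B, which the controlled potential and the tosylate should secure, and C6–H over the benzyloxy-bearing ortho carbon C2, where addition gives a mixed ketal that cannot rearomatize by proton loss and should revert. The undivided cell keeps the medium close to neutral, so acid-assisted loss of benzyl alcohol from that ketal is not promoted, and HFIP loosens the enol chelate and prolongs the life of the radical cation.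

Step 10
Reactants: 18 5,7-bis(benzyloxy)-2-[4,5-dimethoxy-2-(tosyloxy)phenyl]-8-methoxychromen-4-one
Product: 19 5,7-dihydroxy-2-[4,5-dimethoxy-2-(tosyloxy)phenyl]-8-methoxychromen-4-one
Conditions: H2 (1 atm), Pd/C (10%), EtOAc/MeOH, rt
Reagents that add atoms: none
Why: Catalytic hydrogenolysis of the two benzyl aryl ethers; the aryl tosylate and the methyl ethers are inert and the conjugated C2–C3 double bond of a flavone is reduced much more slowly, so the reaction is stopped after uptake of two equivalents of hydrogen.

Step 11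
Reactants: 19 5,7-dihydroxy-2-[4,5-dimethoxy-2-(tosyloxy)phenyl]-8-methoxychromen-4-one
Product: 20 5,7-dihydroxy-2-(2-hydroxy-4,5-dimethoxyphenyl)-8-methoxychromen-4-one
Conditions: KOH (2 M aq), 1,4-dioxane, 70 °C, argon; then 1 M HCl to pH 3
Reagents that add atoms: none
Why: Alkaline hydrolysis of the aryl sulfonate by hydroxide attack at sulfur; the 5,7-bis-phenolate formed at once turns the pyranone into a vinylogous carboxylate and so protects C2 from ring opening, the non-alcoholic medium avoids formation of an alkylating sulfonate ester, and exclusion of air protects the electron-rich phenolate.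

**Compound list**

1 | 2,4-dihydroxybenzaldehyde | O=Cc1ccc(O)cc1O | starting material
2 | benzyl bromide | BrCc1ccccc1 | starting material
3 | 2,4-bis(benzyloxy)benzaldehyde | O=Cc1ccc(OCc2ccccc2)cc1OCc1ccccc1 | intermediate
4 | 2,4-bis(benzyloxy)phenyl formate (not isolated) | O=COc1ccc(OCc2ccccc2)cc1OCc1ccccc1 | intermediate
5 | 2,4-bis(benzyloxy)phenol | Oc1ccc(OCc2ccccc2)cc1OCc1ccccc1 | intermediate
6 | 2,4-bis(benzyloxy)-1-methoxybenzene | COc1ccc(OCc2ccccc2)cc1OCc1ccccc1 | intermediate
7 | 1,5-bis(benzyloxy)-2-bromo-4-methoxybenzene | COc1cc(Br)c(OCc2ccccc2)cc1OCc1ccccc1 | intermediate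
8 | [2,4-bis(benzyloxy)-5-methoxyphenyl]lithium (not isolated) | [Li]c1cc(OC)c(OCc2ccccc2)cc1OCc1ccccc1 | intermediate
9 | lithium 1-[2,4-bis(benzyloxy)-5-methoxyphenyl]-1-[methoxy(methyl)amino]ethanolate (not isolated, racemic) | CON(C)C(C)(O[Li])c1cc(OC)c(OCc2ccccc2)cc1OCc1ccccc1 | intermediate
10 | 1-[2,4-bis(benzyloxy)-5-methoxyphenyl]ethanone | CC(=O)c1cc(OC)c(OCc2ccccc2)cc1OCc1ccccc1 | intermediate
11 | 2-hydroxy-4,5-dimethoxybenzoic acid | COc1cc(O)c(C(=O)O)cc1OC | starting material
12 | methyl 2-hydroxy-4,5-dimethoxybenzoate | COC(=O)c1cc(OC)c(OC)cc1O | intermediate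
13 | methyl 4,5-dimethoxy-2-(tosyloxy)benzoate | COC(=O)c1cc(OC)c(OC)cc1OS(=O)(=O)c1ccc(C)cc1 | intermediate
14 | lithium enolate of 10, lithium 1-[2,4-bis(benzyloxy)-5-methoxyphenyl]ethenolate (not isolated) | [Li]OC(=C)c1cc(OC)c(OCc2ccccc2)cc1OCc1ccccc1 | intermediate
15 | 1-[2,4-bis(benzyloxy)-5-methoxyphenyl]-3-[4,5-dimethoxy-2-(tosyloxy)phenyl]propane-1,3-dione | COc1cc(C(=O)CC(=O)c2cc(OC)c(OC)cc2OS(=O)(=O)c2ccc(C)cc2)c(OCc2ccccc2)cc1OCc1ccccc1 | intermediate
16 | ring A radical cation of the Z-enol of 15, drawn with the charge on the 5-methoxy oxygen (not isolated) | C[O+]c1cc(C(=O)/C=C(\O)c2cc(OC)c(OC)cc2OS(=O)(=O)c2ccc(C)cc2)c(OCc2ccccc2)cc1OCc1ccccc1 | intermediate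
17 | 8a-H arenium cation of 18, drawn as the 8-methoxy oxocarbenium form (not isolated, racemic) | C[O+]=C1C(OCc2ccccc2)=CC(OCc2ccccc2)=C2C(=O)C=C(c3cc(OC)c(OC)cc3OS(=O)(=O)c3ccc(C)cc3)OC12 | intermediate
18 | 5,7-bis(benzyloxy)-2-[4,5-dimethoxy-2-(tosyloxy)phenyl]-8-methoxychromen-4-one | COc1cc(OS(=O)(=O)c2ccc(C)cc2)c(-c2cc(=O)c3c(OCc4ccccc4)cc(OCc4ccccc4)c(OC)c3o2)cc1OC | intermediate
19 | 5,7-dihydroxy-2-[4,5-dimethoxy-2-(tosyloxy)phenyl]-8-methoxychromen-4-one | COc1cc(OS(=O)(=O)c2ccc(C)cc2)c(-c2cc(=O)c3c(O)cc(O)c(OC)c3o2)cc1OC | intermediate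
20 | 5,7-dihydroxy-2-(2-hydroxy-4,5-dimethoxyphenyl)-8-methoxychromen-4-one | COc1cc(O)c(-c2cc(=O)c3c(O)cc(O)c(OC)c3o2)cc1OC | target

**Step count**

Total: 11 steps. Longest linear sequence: 9 steps (steps 1, 2, 3, 4, 5, 8, 9, 10, 11) from 2,4-dihydroxybenzaldehyde; steps 6 and 7 form the ring B branch.

**Steps most likely to fail**

1. Step 9. What may go wrong: the enol oxygen may add at the benzyloxy-bearing ortho carbon of the radical cation with loss of benzyl alcohol, or the benzylic positions or the product flavone may be oxidized further, so that little substitution at C8a–H takes place. Fallback by known chemistry, in which O1 is bought with ring A and the C8 oxygen is added afterwards; it sets out from ester 13 and comes back at 19. The dianion of commercial 1-[2,4-bis(benzyloxy)-6-hydroxyphenyl]ethanone (LiN(SiMe3)2, THF, −78 °C to rt) would be condensed with 13 to give 1-[2,4-bis(benzyloxy)-6-hydroxyphenyl]-3-[4,5-dimethoxy-2-(tosyloxy)phenyl]propane-1,3-dione F1. Acid-catalysed cyclodehydration (TsOH, toluene, reflux) should give 5,7-bis(benzyloxy)-2-[4,5-dimethoxy-2-(tosyloxy)phenyl]chromen-4-one F2. Chelation-directed cleavage of the peri benzyl ether (BCl3, 1 equiv, CH2Cl2, −78 °C) should give 7-(benzyloxy)-5-hydroxy-2-[4,5-dimethoxy-2-(tosyloxy)phenyl]chromen-4-one F3. Elbs persulfate oxidation (K2S2O8, aq KOH, pyridine, rt), which attacks para to the 5-phenolate and therefore at C8, should give potassium 7-(benzyloxy)-5-hydroxy-2-[4,5-dimethoxy-2-(tosyloxy)phenyl]-4-oxochromen-8-yl sulfate F4, and warm dilute HCl should hydrolyse it to 7-(benzyloxy)-5,8-dihydroxy-2-[4,5-dimethoxy-2-(tosyloxy)phenyl]chromen-4-one F5. Methylation with Me2SO4 (1.1 equiv) and K2CO3 in acetone, which spares the chelated 5-OH, should give 7-(benzyloxy)-5-hydroxy-8-methoxy-2-[4,5-dimethoxy-2-(tosyloxy)phenyl]chromen-4-one F6. Hydrogenolysis (H2, Pd/C) then gives 19, and step 11 completes the route.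

2. Step 8. What may go wrong: acylation of the enolate by the hindered, electron-rich ester may be slow, which leaves time for sulfonyl transfer from the tosylate to the enolate or to the amide base and for retro-Claisen cleavage on warming. Fallback by aldol addition and oxidation; it sets out from ketone 10 and comes back at 15. Commercial 2-hydroxy-4,5-dimethoxybenzaldehyde would be tosylated (TsCl, K2CO3, acetone) to 4,5-dimethoxy-2-(tosyloxy)benzaldehyde F7. The enolate of 10 (LiN(SiMe3)2, 1.05 equiv, THF, −78 °C) would add to F7 at −78 °C to give racemic 1-[2,4-bis(benzyloxy)-5-methoxyphenyl]-3-hydroxy-3-[4,5-dimethoxy-2-(tosyloxy)phenyl]propan-1-one F8. Oxidation of the β-hydroxy ketone with Dess–Martin periodinane in CH2Cl2 then gives 15. The sulfonate meets only one equivalent of base, at low temperature, and a far more reactive electrophile.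

3. Step 11. What may go wrong: sulfur–oxygen cleavage may be slow on the electron-rich dianion of 19, which forces long heating and lets traces of air oxidize the polyphenolate. Fallback by reversing the order of the two deprotections; it sets out from 18 and comes back at 20. In 18 the sulfonate is not deactivated by phenolates and no free polyphenol is exposed to base, so brief treatment with aqueous LiOH in THF at 40 °C should give 5,7-bis(benzyloxy)-2-(2-hydroxy-4,5-dimethoxyphenyl)-8-methoxychromen-4-one F9. Hydrogenolysis under the conditions of step 10 then gives 20 directly.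

**Further compounds**

F1 | step 9 | 1-[2,4-bis(benzyloxy)-6-hydroxyphenyl]-3-[4,5-dimethoxy-2-(tosyloxy)phenyl]propane-1,3-dione | COc1cc(OS(=O)(=O)c2ccc(C)cc2)c(C(=O)CC(=O)c2c(O)cc(OCc3ccccc3)cc2OCc2ccccc2)cc1OC
F2 | step 9 | 5,7-bis(benzyloxy)-2-[4,5-dimethoxy-2-(tosyloxy)phenyl]chromen-4-one | COc1cc(OS(=O)(=O)c2ccc(C)cc2)c(-c2cc(=O)c3c(OCc4ccccc4)cc(OCc4ccccc4)cc3o2)cc1OC
F3 | step 9 | 7-(benzyloxy)-5-hydroxy-2-[4,5-dimethoxy-2-(tosyloxy)phenyl]chromen-4-one | COc1cc(OS(=O)(=O)c2ccc(C)cc2)c(-c2cc(=O)c3c(O)cc(OCc4ccccc4)cc3o2)cc1OC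
F4 | step 9 | potassium 7-(benzyloxy)-5-hydroxy-2-[4,5-dimethoxy-2-(tosyloxy)phenyl]-4-oxochromen-8-yl sulfate | COc1cc(OS(=O)(=O)c2ccc(C)cc2)c(-c2cc(=O)c3c(O)cc(OCc4ccccc4)c(OS(=O)(=O)[O-])c3o2)cc1OC.[K+]
F5 | step 9 | 7-(benzyloxy)-5,8-dihydroxy-2-[4,5-dimethoxy-2-(tosyloxy)phenyl]chromen-4-one | COc1cc(OS(=O)(=O)c2ccc(C)cc2)c(-c2cc(=O)c3c(O)cc(OCc4ccccc4)c(O)c3o2)cc1OC
F6 | step 9 | 7-(benzyloxy)-5-hydroxy-8-methoxy-2-[4,5-dimethoxy-2-(tosyloxy)phenyl]chromen-4-one | COc1cc(OS(=O)(=O)c2ccc(C)cc2)c(-c2cc(=O)c3c(O)cc(OCc4ccccc4)c(OC)c3o2)cc1OC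
F7 | step 8 | 4,5-dimethoxy-2-(tosyloxy)benzaldehyde | COc1cc(OS(=O)(=O)c2ccc(C)cc2)c(C=O)cc1OC
F8 | step 8 | 1-[2,4-bis(benzyloxy)-5-methoxyphenyl]-3-hydroxy-3-[4,5-dimethoxy-2-(tosyloxy)phenyl]propan-1-one (racemic) | COc1cc(C(=O)CC(O)c2cc(OC)c(OC)cc2OS(=O)(=O)c2ccc(C)cc2)c(OCc2ccccc2)cc1OCc1ccccc1
F9 | step 11 | 5,7-bis(benzyloxy)-2-(2-hydroxy-4,5-dimethoxyphenyl)-8-methoxychromen-4-one | COc1cc(O)c(-c2cc(=O)c3c(OCc4ccccc4)cc(OCc4ccccc4)c(OC)c3o2)cc1OC
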